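**Plan**

1. Labdane numbering is used (ring A: C1–C5 and C10; ring B: C5–C10; side chain C11–C16 on C9; C17 on C8; C20 on C10). The retrosynthesis first cuts the acetate and C8–C17 (Stille hydroxymethylation of a C7=C8 enol triflate). It then cuts C9–C11 (Negishi coupling at a C9 enol triflate, the carbonyl being moved from C9 to C8 by hydroboration and oxidation).
2. Ring A is then cut at C1–C10 and C2–C3. Both bonds arise in one tandem Michael/carbonyl-addition annulation in which phenyl vinyl sulfone delivers C1–C2.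
3. Enabling feature: in ring B, C10 is α to a temporary C9 ketone, so it is an enolate carbon. The gem-dimethyl carbon C4 on C5 carries C3 as a non-enolisable aldehyde. Nucleophilic C10 and electrophilic C3 therefore stand 1,4 across C5–C4, and a two-carbon acceptor/donor closes the six-membered ring A.
4. The last cut is C4–C5 (enantioselective Mukaiyama–Michael addition to 2-methylcyclohex-2-enone). Forward order: ring B is bought, C4–C5 is made, ring A is closed in the key step, the helpers are removed (the sulfonyl group on C2; the C9 carbonyl after it has served for side-chain attachment), and C17 is added last.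
5. Stereochemistry: C5 from the chiral catalyst; C10 from attack anti to the C5 substituent; C3 from equilibration to the equatorial alkoxide; C9 from α-face hydroboration (also the thermodynamic epimer next to the C8 ketone); C13 from (R)-methyl hydrogen 3-methylglutarate.

Key step: step 3

Assumption: the (S)-configured oxazaborolidinium catalyst is taken to shield the enone face that leads to the (R)-adduct 3; if the sense is the opposite, its antipode is used and nothing else changes.

**Route**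

Step 1
Reactants: 1 2-methylcyclohex-2-en-1-one; 2 1-methoxy-2-methyl-1-(trimethylsilyloxy)prop-1-ene
Product: 3 methyl 2-methyl-2-[(1R)-2-methyl-3-(trimethylsilyloxy)cyclohex-2-en-1-yl]propanoate
Conditions: (S)-3,3-diphenyl-1-(o-tolyl)tetrahydro-1H,3H-pyrrolo[1,2-c][1,3,2]oxazaborole·HN(SO2CF3)2 (10 mol %), Ph3PO (25 mol %), toluene, −20 °C; non-aqueous work-up
Reagents that add atoms: none
Why: Mukaiyama–Michael addition of the isobutyrate silyl ketene acetal to the β-carbon of the Lewis-acid-bound enone, in which the chiral oxazaborolidinium shields one enone face and so sets the ring stereocentre (R), while silyl transfer to oxygen gives the regiodefined tetrasubstituted enol silane.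

Step 2
Reactants: 3 methyl 2-methyl-2-[(1R)-2-methyl-3-(trimethylsilyloxy)cyclohex-2-en-1-yl]propanoate
Product: 4 2-methyl-2-[(1R)-2-methyl-3-(trimethylsilyloxy)cyclohex-2-en-1-yl]propanal
Conditions: i-Bu2AlH (1.1 equiv), CH2Cl2, −78 °C; MeOH, then aq. KNaC4H4O6 at pH 7
Reagents that add atoms: none
Why: Partial reduction of an ester with i-Bu2AlH: the hindered α-quaternary ester should stop at the aluminium hemiacetal at low temperature and release the aldehyde on work-up, the enol silane is inert to the hydride, and no stereocentre is touched.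

Step 3
Reactants: 4 2-methyl-2-[(1R)-2-methyl-3-(trimethylsilyloxy)cyclohex-2-en-1-yl]propanal; 5 phenyl vinyl sulfone
Product: 8 (4aS,6R,7R,8aS)-6-hydroxy-5,5,8a-trimethyl-7-(phenylsulfonyl)octahydronaphthalen-1(2H)-one, via enolate 6 (not isolated), via sulfonyl carbanion 7 (not isolated)
Conditions: (Me2N)3S[Me3SiF2] (1.1 equiv), 5 (2 equiv), THF, −78 → −20 °C; AcOH quench
Reagents that add atoms: none
Why: Fluoride removes the silyl group of 4 to give the regiodefined tetrasubstituted enolate 6, whose C10 adds to the β-carbon of the vinyl sulfone (Michael addition, C1–C10), and the resulting α-sulfonyl carbanion 7 adds at once to the pendant aldehyde (C2–C3) before it is protonated. The closest known reaction type is the Michael-initiated ring closure, that is conjugate addition to a vinyl sulfone followed by intramolecular trapping of the α-sulfonyl carbanion by a carbonyl group (tandem Michael/aldol annulation). Ring A is closed in the second event by a 6-exo-trig addition to the C3 carbonyl; ring B is present from the start. C10 is controlled by the C5 substituent, which sits pseudoaxial to avoid A(1,2) strain with the C10 methyl, so the acceptor enters on the opposite face (C1 trans to C4, hence the trans-decalin); C2 carries the sulfonyl group equatorial to avoid a syn-axial clash with the C10 methyl; C3 is set by the reversibility of the carbanion–aldehyde addition, which should let the equatorial alkoxide accumulate. The step needs regioselectivity for C10 over C8 and chemoselectivity for conjugate addition over aldol addition of the enolate to the aldehyde; the first is secured by the enol silane position fixed in step 1 and the absence of a proton source, the second by the aldehyde being neopentyl and non-enolisable, out of reach of C10 within the molecule (four-membered ring) and hindered between molecules.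

Step 4
Reactants: 8 (4aS,6R,7R,8aS)-6-hydroxy-5,5,8a-trimethyl-7-(phenylsulfonyl)octahydronaphthalen-1(2H)-one
Product: 9 (4aS,6S,8aS)-6-hydroxy-5,5,8a-trimethyloctahydronaphthalen-1(2H)-one
Conditions: Na(Hg) (6% Na), Na2HPO4, MeOH–THF, −20 °C
Reagents that add atoms: none
Why: Reductive desulfonylation: electron transfer cleaves the C–S bond and the carbanion should be protonated by methanol faster than it can expel the poor β-hydroxide leaving group, which erases the C2 centre and leaves the other stereocentres untouched.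

Step 5
Reactants: 9 (4aS,6S,8aS)-6-hydroxy-5,5,8a-trimethyloctahydronaphthalen-1(2H)-one
Product: 10 (4aS,6S,8aS)-6-[(tert-butyldimethylsilyl)oxy]-5,5,8a-trimethyloctahydronaphthalen-1(2H)-one
Conditions: TBSOTf, 2,6-lutidine, CH2Cl2, −78 → 0 °C
Reagents that add atoms: tert-butyldimethylsilyl trifluoromethanesulfonate, CC(C)(C)[Si](C)(C)OS(=O)(=O)C(F)(F)F
Why: O-Silylation of the hindered neopentyl secondary alcohol with the silyl triflate and a hindered base, which is faster than enol silane formation at the ketone under these conditions; configuration at C3 is retained.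

Step 6
Reactants: 10 (4aS,6S,8aS)-6-[(tert-butyldimethylsilyl)oxy]-5,5,8a-trimethyloctahydronaphthalen-1(2H)-one
Product: 12 (4aS,6S,8aS)-6-[(tert-butyldimethylsilyl)oxy]-5,5,8a-trimethyl-3,4,4a,5,6,7,8,8a-octahydronaphthalen-1-yl trifluoromethanesulfonate, via potassium enolate 11 (not isolated)
Conditions: KN(SiMe3)2, THF, −78 °C; then PhNTf2, −78 → 0 °C
Reagents that add atoms: N-phenylbis(trifluoromethanesulfonimide), O=S(=O)(N(c1ccccc1)S(=O)(=O)C(F)(F)F)C(F)(F)F
Why: Enol triflate formation: deprotonation can occur only at C8 because C10 is quaternary, and O-sulfonylation of the enolate gives the C8=C9 vinyl triflate without touching a stereocentre.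

Step 7
Reactants: 13 (3R)-5-methoxy-3-methyl-5-oxopentanoic acid [(R)-methyl hydrogen 3-methylglutarate]
Product: 14 methyl (3R)-5-hydroxy-3-methylpentanoate
Conditions: BH3·SMe2, THF, 0 °C → rt; MeOH quench; used without delay
Reagents that add atoms: none
Why: Chemoselective borane reduction of the free carboxylic acid (via the acyloxyborane) in the presence of the methyl ester; the stereocentre is not involved.

Step 8
Reactants: 14 methyl (3R)-5-hydroxy-3-methylpentanoate
Product: 15 methyl (3S)-5-iodo-3-methylpentanoate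
Conditions: I2, PPh3, imidazole, CH2Cl2, 0 °C
Reagents that add atoms: iodine, II
Why: Appel-type iodination: the primary alcohol is activated as an alkoxyphosphonium ion and displaced by iodide, the remote stereocentre keeping its geometry (the descriptor changes only through the priority rules).

Step 9
Reactants: 12 (4aS,6S,8aS)-6-[(tert-butyldimethylsilyl)oxy]-5,5,8a-trimethyl-3,4,4a,5,6,7,8,8a-octahydronaphthalen-1-yl trifluoromethanesulfonate; 15 methyl (3S)-5-iodo-3-methylpentanoate
Product: 17 methyl (3R)-5-[(4aR,6S,8aS)-6-[(tert-butyldimethylsilyl)oxy]-5,5,8a-trimethyl-3,4,4a,5,6,7,8,8a-octahydronaphthalen-1-yl]-3-methylpentanoate, via alkylzinc iodide 16 (not isolated)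
Conditions: Zn dust (activated by BrCH2CH2Br and Me3SiCl), LiCl, THF, 40 °C; then 12, PdCl2(dppf) (5 mol %), THF–NMP, 60 °C
Reagents that add atoms: none
Why: Negishi coupling: zinc inserts into the primary C–I bond, the ester-tolerant alkylzinc transmetalates to the vinylpalladium species formed by oxidative addition of the triflate, and reductive elimination forms C9–C11 with no stereocentre affected.

Step 10
Reactants: 17 methyl (3R)-5-[(4aR,6S,8aS)-6-[(tert-butyldimethylsilyl)oxy]-5,5,8a-trimethyl-3,4,4a,5,6,7,8,8a-octahydronaphthalen-1-yl]-3-methylpentanoate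
Product: 19 methyl (3R)-5-[(1R,2R,4aR,6S,8aS)-6-[(tert-butyldimethylsilyl)oxy]-2-hydroxy-5,5,8a-trimethyldecahydronaphthalen-1-yl]-3-methylpentanoate, via alkylborane 18 (not isolated)
Conditions: BH3·THF, THF, 0 °C → rt (short reaction time); then 30% H2O2, aq. NaOAc, 0 °C → rt
Reagents that add atoms: hydrogen peroxide, OO
Why: Hydroboration–oxidation: boron adds to the less substituted C8 and hydrogen to C9, syn and from the α face opposite the axial C10 methyl, which sets H9 α (side chain β), and oxidation with retention gives the 8α-alcohol.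

Step 11
Reactants: 19 methyl (3R)-5-[(1R,2R,4aR,6S,8aS)-6-[(tert-butyldimethylsilyl)oxy]-2-hydroxy-5,5,8a-trimethyldecahydronaphthalen-1-yl]-3-methylpentanoate
Product: 20 methyl (3R)-5-[(1R,4aR,6S,8aS)-6-[(tert-butyldimethylsilyl)oxy]-5,5,8a-trimethyl-2-oxodecahydronaphthalen-1-yl]-3-methylpentanoate
Conditions: DMP [1,1,1-tris(acetyloxy)-1,1-dihydro-1,2-benziodoxol-3(1H)-one], CH2Cl2, rt
Reagents that add atoms: none
Why: Dess–Martin oxidation of the secondary alcohol to the C8 ketone; C9, now α to the ketone, already carries the equatorial side chain, which is the thermodynamically preferred arrangement, so no epimerisation is expected.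

Step 12
Reactants: 20 methyl (3R)-5-[(1R,4aR,6S,8aS)-6-[(tert-butyldimethylsilyl)oxy]-5,5,8a-trimethyl-2-oxodecahydronaphthalen-1-yl]-3-methylpentanoate
Product: 22 methyl (3R)-5-[(1R,4aR,6S,8aS)-6-[(tert-butyldimethylsilyl)oxy]-5,5,8a-trimethyl-2-{[(trifluoromethyl)sulfonyl]oxy}-1,4,4a,5,6,7,8,8a-octahydronaphthalen-1-yl]-3-methylpentanoate, via potassium enolate 21 (not isolated)
Conditions: KN(SiMe3)2 (1.05 equiv), THF, −78 °C; then PhNTf2
Reagents that add atoms: N-phenylbis(trifluoromethanesulfonimide), O=S(=O)(N(c1ccccc1)S(=O)(=O)C(F)(F)F)C(F)(F)F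
Why: Regioselective enol triflate formation: the bulky amide base should remove a proton kinetically from the C7 methylene, not from the hindered tertiary C9 or the less acidic ester, and O-sulfonylation fixes the double bond at C7=C8 with C9 unchanged.

Step 13
Reactants: 22 methyl (3R)-5-[(1R,4aR,6S,8aS)-6-[(tert-butyldimethylsilyl)oxy]-5,5,8a-trimethyl-2-{[(trifluoromethyl)sulfonyl]oxy}-1,4,4a,5,6,7,8,8a-octahydronaphthalen-1-yl]-3-methylpentanoate
Product: 23 methyl (3R)-5-[(1R,4aR,6S,8aR)-6-[(tert-butyldimethylsilyl)oxy]-2-(hydroxymethyl)-5,5,8a-trimethyl-1,4,4a,5,6,7,8,8a-octahydronaphthalen-1-yl]-3-methylpentanoate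
Conditions: Bu3SnCH2OH, Pd(PPh3)4 (10 mol %), LiCl, 1,4-dioxane, 95 °C
Reagents that add atoms: (tributylstannyl)methanol, CCCC[Sn](CCCC)(CCCC)CO
Why: Stille coupling of the vinyl triflate with the hydroxymethyl stannane (oxidative addition to zerovalent palladium, transmetalation, reductive elimination) installs C17 on C8 without moving the C7=C8 double bond; no stereocentre is formed.

Step 14
Reactants: 23 methyl (3R)-5-[(1R,4aR,6S,8aR)-6-[(tert-butyldimethylsilyl)oxy]-2-(hydroxymethyl)-5,5,8a-trimethyl-1,4,4a,5,6,7,8,8a-octahydronaphthalen-1-yl]-3-methylpentanoate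
Product: 24 methyl (3R)-5-[(1R,4aR,6S,8aR)-2-(acetoxymethyl)-6-[(tert-butyldimethylsilyl)oxy]-5,5,8a-trimethyl-1,4,4a,5,6,7,8,8a-octahydronaphthalen-1-yl]-3-methylpentanoate
Conditions: Ac2O, pyridine, DMAP (cat.), CH2Cl2, 0 °C → rt
Reagents that add atoms: acetic anhydride, CC(=O)OC(C)=O
Why: DMAP-catalysed acylation of the primary allylic alcohol, the C3 oxygen being masked as its silyl ether so that only C17 is acetylated.

Step 15
Reactants: 24 methyl (3R)-5-[(1R,4aR,6S,8aR)-2-(acetoxymethyl)-6-[(tert-butyldimethylsilyl)oxy]-5,5,8a-trimethyl-1,4,4a,5,6,7,8,8a-octahydronaphthalen-1-yl]-3-methylpentanoate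
Product: 25 methyl (3R)-5-[(1R,4aR,6S,8aR)-2-(acetoxymethyl)-6-hydroxy-5,5,8a-trimethyl-1,4,4a,5,6,7,8,8a-octahydronaphthalen-1-yl]-3-methylpentanoate
Conditions: HF·pyridine, THF, 0 °C → rt
Reagents that add atoms: none
Why: Fluoride-driven cleavage of the silyl ether (desilylation) under buffered acidic conditions that should leave the allylic acetate and the methyl ester intact, with retention at C3.

**Compound list**

1 | 2-methylcyclohex-2-en-1-one | CC1=CCCCC1=O | starting material
2 | 1-methoxy-2-methyl-1-(trimethylsilyloxy)prop-1-ene | COC(O[Si](C)(C)C)=C(C)C | starting material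
3 | methyl 2-methyl-2-[(1R)-2-methyl-3-(trimethylsilyloxy)cyclohex-2-en-1-yl]propanoate | COC(=O)C(C)(C)[C@@H]1CCCC(O[Si](C)(C)C)=C1C | intermediate
4 | 2-methyl-2-[(1R)-2-methyl-3-(trimethylsilyloxy)cyclohex-2-en-1-yl]propanal | O=CC(C)(C)[C@@H]1CCCC(O[Si](C)(C)C)=C1C | intermediate
5 | phenyl vinyl sulfone (ethenylsulfonylbenzene) | C=CS(=O)(=O)c1ccccc1 | starting material
6 | tris(dimethylamino)sulfonium (3R)-2-methyl-3-(2-methyl-1-oxopropan-2-yl)cyclohex-1-en-1-olate | O=CC(C)(C)[C@@H]1CCCC([O-])=C1C.CN(C)[S+](N(C)C)N(C)C | intermediate (not isolated)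
7 | tris(dimethylamino)sulfonium 2-[(1S,2S)-1-methyl-2-(2-methyl-1-oxopropan-2-yl)-6-oxocyclohexyl]-1-(phenylsulfonyl)ethan-1-ide | O=C1CCC[C@@H](C(C)(C)C=O)[C@]1(C)C[CH-]S(=O)(=O)c1ccccc1.CN(C)[S+](N(C)C)N(C)C | intermediate (not isolated)
8 | (4aS,6R,7R,8aS)-6-hydroxy-5,5,8a-trimethyl-7-(phenylsulfonyl)octahydronaphthalen-1(2H)-one | O=C1CCC[C@H]2C(C)(C)[C@@H](O)[C@H](S(=O)(=O)c3ccccc3)C[C@]12C | intermediate
9 | (4aS,6S,8aS)-6-hydroxy-5,5,8a-trimethyloctahydronaphthalen-1(2H)-one | O=C1CCC[C@H]2C(C)(C)[C@@H](O)CC[C@]12C | intermediate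
10 | (4aS,6S,8aS)-6-[(tert-butyldimethylsilyl)oxy]-5,5,8a-trimethyloctahydronaphthalen-1(2H)-one | O=C1CCC[C@H]2C(C)(C)[C@@H](O[Si](C)(C)C(C)(C)C)CC[C@]12C | intermediate
11 | potassium (4aS,6S,8aS)-6-[(tert-butyldimethylsilyl)oxy]-5,5,8a-trimethyl-3,4,4a,5,6,7,8,8a-octahydronaphthalen-1-olate | [K+].[O-]C1=CCC[C@H]2C(C)(C)[C@@H](O[Si](C)(C)C(C)(C)C)CC[C@]12C | intermediate (not isolated)
12 | (4aS,6S,8aS)-6-[(tert-butyldimethylsilyl)oxy]-5,5,8a-trimethyl-3,4,4a,5,6,7,8,8a-octahydronaphthalen-1-yl trifluoromethanesulfonate | FC(F)(F)S(=O)(=O)OC1=CCC[C@H]2C(C)(C)[C@@H](O[Si](C)(C)C(C)(C)C)CC[C@]12C | intermediate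
13 | (3R)-5-methoxy-3-methyl-5-oxopentanoic acid [(R)-methyl hydrogen 3-methylglutarate] | COC(=O)C[C@H](C)CC(=O)O | starting material
14 | methyl (3R)-5-hydroxy-3-methylpentanoate | COC(=O)C[C@H](C)CCO | intermediate
15 | methyl (3S)-5-iodo-3-methylpentanoate | COC(=O)C[C@H](C)CCI | intermediate
16 | [(3S)-5-methoxy-3-methyl-5-oxopentyl]zinc iodide | COC(=O)C[C@H](C)CC[Zn]I | intermediate (not isolated)
17 | methyl (3R)-5-[(4aR,6S,8aS)-6-[(tert-butyldimethylsilyl)oxy]-5,5,8a-trimethyl-3,4,4a,5,6,7,8,8a-octahydronaphthalen-1-yl]-3-methylpentanoate | COC(=O)C[C@H](C)CCC1=CCC[C@H]2C(C)(C)[C@@H](O[Si](C)(C)C(C)(C)C)CC[C@]12C | intermediate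
18 | methyl (3R)-5-[(1S,2R,4aR,6S,8aR)-2-boranyl-6-[(tert-butyldimethylsilyl)oxy]-5,5,8a-trimethyldecahydronaphthalen-1-yl]-3-methylpentanoate | COC(=O)C[C@H](C)CC[C@H]1[C@H](B)CC[C@H]2C(C)(C)[C@@H](O[Si](C)(C)C(C)(C)C)CC[C@]12C | intermediate (not isolated)
19 | methyl (3R)-5-[(1R,2R,4aR,6S,8aS)-6-[(tert-butyldimethylsilyl)oxy]-2-hydroxy-5,5,8a-trimethyldecahydronaphthalen-1-yl]-3-methylpentanoate | COC(=O)C[C@H](C)CC[C@H]1[C@H](O)CC[C@H]2C(C)(C)[C@@H](O[Si](C)(C)C(C)(C)C)CC[C@]12C | intermediate
20 | methyl (3R)-5-[(1R,4aR,6S,8aS)-6-[(tert-butyldimethylsilyl)oxy]-5,5,8a-trimethyl-2-oxodecahydronaphthalen-1-yl]-3-methylpentanoate | COC(=O)C[C@H](C)CC[C@H]1C(=O)CC[C@H]2C(C)(C)[C@@H](O[Si](C)(C)C(C)(C)C)CC[C@]12C | intermediate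
21 | potassium (1R,4aR,6S,8aS)-6-[(tert-butyldimethylsilyl)oxy]-1-[(3R)-5-methoxy-3-methyl-5-oxopentyl]-5,5,8a-trimethyl-1,4,4a,5,6,7,8,8a-octahydronaphthalen-2-olate | [K+].COC(=O)C[C@H](C)CC[C@H]1C([O-])=CC[C@H]2C(C)(C)[C@@H](O[Si](C)(C)C(C)(C)C)CC[C@]12C | intermediate (not isolated)
22 | methyl (3R)-5-[(1R,4aR,6S,8aS)-6-[(tert-butyldimethylsilyl)oxy]-5,5,8a-trimethyl-2-{[(trifluoromethyl)sulfonyl]oxy}-1,4,4a,5,6,7,8,8a-octahydronaphthalen-1-yl]-3-methylpentanoate | COC(=O)C[C@H](C)CC[C@H]1C(OS(=O)(=O)C(F)(F)F)=CC[C@H]2C(C)(C)[C@@H](O[Si](C)(C)C(C)(C)C)CC[C@]12C | intermediate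
23 | methyl (3R)-5-[(1R,4aR,6S,8aR)-6-[(tert-butyldimethylsilyl)oxy]-2-(hydroxymethyl)-5,5,8a-trimethyl-1,4,4a,5,6,7,8,8a-octahydronaphthalen-1-yl]-3-methylpentanoate | COC(=O)C[C@H](C)CC[C@H]1C(CO)=CC[C@H]2C(C)(C)[C@@H](O[Si](C)(C)C(C)(C)C)CC[C@]12C | intermediate
24 | methyl (3R)-5-[(1R,4aR,6S,8aR)-2-(acetoxymethyl)-6-[(tert-butyldimethylsilyl)oxy]-5,5,8a-trimethyl-1,4,4a,5,6,7,8,8a-octahydronaphthalen-1-yl]-3-methylpentanoate | COC(=O)C[C@H](C)CC[C@H]1C(COC(C)=O)=CC[C@H]2C(C)(C)[C@@H](O[Si](C)(C)C(C)(C)C)CC[C@]12C | intermediate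
25 | methyl (3R)-5-[(1R,4aR,6S,8aR)-2-(acetoxymethyl)-6-hydroxy-5,5,8a-trimethyl-1,4,4a,5,6,7,8,8a-octahydronaphthalen-1-yl]-3-methylpentanoate (methyl 17-acetoxy-3β-hydroxylabd-7-en-15-oate) | COC(=O)C[C@H](C)CC[C@H]1C(COC(C)=O)=CC[C@H]2C(C)(C)[C@@H](O)CC[C@]12C | target

**Totals**

Total step count: 15. Longest linear sequence: 13 (steps 1–6 and 9–15).

**Steps most likely to fail**

Step 3. The sulfonyl carbanion may be quenched by proton transfer before it reaches the aldehyde, the free enolate may add to the aldehyde of a second molecule, or the carbonyl addition may not equilibrate to the equatorial alkoxide at C3. The fallback builds the two ring A bonds in separate, Lewis-acid and amine-mediated operations with acrolein as the two-carbon unit. It sets out from 4: Mukaiyama–Michael addition to acrolein (BF3·OEt2, i-PrOH as silyl acceptor, CH2Cl2, −78 °C) should give 3-[(1S,2S)-1-methyl-2-(2-methyl-1-oxopropan-2-yl)-6-oxocyclohexyl]propanal F7. An amine-catalysed intramolecular aldol addition (pyrrolidine, AcOH), in which only the CH2CHO arm can form an enamine, should close ring A to (2R,3S,4aS,8aS)-3-hydroxy-4,4,8a-trimethyl-8-oxodecahydronaphthalene-2-carbaldehyde F8. Silylation (TBSOTf, 2,6-lutidine) would give (2R,3S,4aS,8aS)-3-[(tert-butyldimethylsilyl)oxy]-4,4,8a-trimethyl-8-oxodecahydronaphthalene-2-carbaldehyde F9, and Tsuji–Wilkinson decarbonylation with stoichiometric RhCl(PPh3)3 (PhCN, 130 °C) comes back to the route at 10. If only the C3 configuration is at fault, Dess–Martin oxidation and NaBH4 reduction of the C3 alcohol at the stage of 25 should correct it.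

Step 1. Turnover may be slow with the α-substituted enone, and an achiral silyl-cation pathway may erode the facial selectivity. The fallback takes the ring stereocentre from a carbinol by sigmatropic chirality transfer. It sets out from 1: Corey–Bakshi–Shibata reduction (BH3·SMe2, the 1-methyl-3,3-diphenyl-oxazaborolidine antipode that gives the S alcohol) should give (1S)-2-methylcyclohex-2-en-1-ol F1, and acylation with isobutyryl chloride gives (1S)-2-methylcyclohex-2-en-1-yl 2-methylpropanoate F2. Ireland–Claisen rearrangement (LiN(i-Pr)2, Me3SiCl, THF, −78 °C → reflux) transfers the configuration suprafacially and should give 2-methyl-2-[(1R)-2-methylcyclohex-2-en-1-yl]propanoic acid F3. Esterification (Me3SiCHN2) gives methyl 2-methyl-2-[(1R)-2-methylcyclohex-2-en-1-yl]propanoate F4; hydroboration–oxidation gives methyl 2-[(1R,2R,3R)-3-hydroxy-2-methylcyclohexyl]-2-methylpropanoate F5; Dess–Martin oxidation gives methyl 2-methyl-2-[(1R,2R)-2-methyl-3-oxocyclohexyl]propanoate F6. Thermodynamic silylation (Me3SiCl, NaI, Et3N, MeCN) comes back to the route at 3.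

Step 10. Hydroboration of the hindered trisubstituted alkene next to the quaternary C10 may be slow enough for borane to start reducing the methyl ester. The fallback brings in the C8 oxygen before the coupling. It sets out from 10: enolate hydroxylation (KN(SiMe3)2, then 2-(phenylsulfonyl)-3-phenyloxaziridine) should give (2R,4aS,6S,8aS)-6-[(tert-butyldimethylsilyl)oxy]-2-hydroxy-5,5,8a-trimethyloctahydronaphthalen-1(2H)-one F10. Silylation (Et3SiOTf, 2,6-lutidine) gives (2R,4aS,6S,8aS)-6-[(tert-butyldimethylsilyl)oxy]-5,5,8a-trimethyl-2-[(triethylsilyl)oxy]octahydronaphthalen-1(2H)-one F11. Triflation (KN(SiMe3)2, PhNTf2) gives (4aS,6S,8aS)-6-[(tert-butyldimethylsilyl)oxy]-5,5,8a-trimethyl-2-[(triethylsilyl)oxy]-3,4,4a,5,6,7,8,8a-octahydronaphthalen-1-yl trifluoromethanesulfonate F12. Negishi coupling with 16 under the conditions of step 9 gives methyl (3R)-5-[(4aR,6S,8aS)-6-[(tert-butyldimethylsilyl)oxy]-5,5,8a-trimethyl-2-[(triethylsilyl)oxy]-3,4,4a,5,6,7,8,8a-octahydronaphthalen-1-yl]-3-methylpentanoate F13. Mild acid hydrolysis of the enol silane (AcOH–THF–H2O), with protonation at C9 under thermodynamic control, comes back to the route at 20.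

**Further compounds**

F1 | step 1 | (1S)-2-methylcyclohex-2-en-1-ol | O[C@H]1CCCC=C1C
F2 | step 1 | (1S)-2-methylcyclohex-2-en-1-yl 2-methylpropanoate | CC(C)C(=O)O[C@H]1CCCC=C1C
F3 | step 1 | 2-methyl-2-[(1R)-2-methylcyclohex-2-en-1-yl]propanoic acid | OC(=O)C(C)(C)[C@@H]1CCCC=C1C
F4 | step 1 | methyl 2-methyl-2-[(1R)-2-methylcyclohex-2-en-1-yl]propanoate | COC(=O)C(C)(C)[C@@H]1CCCC=C1C
F5 | step 1 | methyl 2-[(1R,2R,3R)-3-hydroxy-2-methylcyclohexyl]-2-methylpropanoate | COC(=O)C(C)(C)[C@@H]1CCC[C@@H](O)[C@@H]1C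
F6 | step 1 | methyl 2-methyl-2-[(1R,2R)-2-methyl-3-oxocyclohexyl]propanoate | COC(=O)C(C)(C)[C@@H]1CCCC(=O)[C@@H]1C
F7 | step 3 | 3-[(1S,2S)-1-methyl-2-(2-methyl-1-oxopropan-2-yl)-6-oxocyclohexyl]propanal | O=C1CCC[C@@H](C(C)(C)C=O)[C@]1(C)CCC=O
F8 | step 3 | (2R,3S,4aS,8aS)-3-hydroxy-4,4,8a-trimethyl-8-oxodecahydronaphthalene-2-carbaldehyde | O=C1CCC[C@H]2C(C)(C)[C@@H](O)[C@H](C=O)C[C@]12C
F9 | step 3 | (2R,3S,4aS,8aS)-3-[(tert-butyldimethylsilyl)oxy]-4,4,8a-trimethyl-8-oxodecahydronaphthalene-2-carbaldehyde | O=C1CCC[C@H]2C(C)(C)[C@@H](O[Si](C)(C)C(C)(C)C)[C@H](C=O)C[C@]12C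
F10 | step 10 | (2R,4aS,6S,8aS)-6-[(tert-butyldimethylsilyl)oxy]-2-hydroxy-5,5,8a-trimethyloctahydronaphthalen-1(2H)-one | O=C1[C@H](O)CC[C@H]2C(C)(C)[C@@H](O[Si](C)(C)C(C)(C)C)CC[C@]12C
F11 | step 10 | (2R,4aS,6S,8aS)-6-[(tert-butyldimethylsilyl)oxy]-5,5,8a-trimethyl-2-[(triethylsilyl)oxy]octahydronaphthalen-1(2H)-one | O=C1[C@H](O[Si](CC)(CC)CC)CC[C@H]2C(C)(C)[C@@H](O[Si](C)(C)C(C)(C)C)CC[C@]12C
F12 | step 10 | (4aS,6S,8aS)-6-[(tert-butyldimethylsilyl)oxy]-5,5,8a-trimethyl-2-[(triethylsilyl)oxy]-3,4,4a,5,6,7,8,8a-octahydronaphthalen-1-yl trifluoromethanesulfonate | FC(F)(F)S(=O)(=O)OC1=C(O[Si](CC)(CC)CC)CC[C@H]2C(C)(C)[C@@H](O[Si](C)(C)C(C)(C)C)CC[C@]12C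
F13 | step 10 | methyl (3R)-5-[(4aR,6S,8aS)-6-[(tert-butyldimethylsilyl)oxy]-5,5,8a-trimethyl-2-[(triethylsilyl)oxy]-3,4,4a,5,6,7,8,8a-octahydronaphthalen-1-yl]-3-methylpentanoate | COC(=O)C[C@H](C)CCC1=C(O[Si](CC)(CC)CC)CC[C@H]2C(C)(C)[C@@H](O[Si](C)(C)C(C)(C)C)CC[C@]12C
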